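## The problem

Target 18 is an unsymmetrical dimer. Two (3R,4S)-3,4,5-trimethyl-2-benzopyran units are joined C7 to C7' through one methylene carbon (C9). One half is a 6,8-dihydroxyisochroman; the other is the same skeleton two hydrogens poorer, a 6-hydroxy-8-oxo quinone methide in which C1 is a vinylogous ester carbon.

Each carbocycle is hexasubstituted, so placing six different substituents around the benzene ring is the central skeletal task. The four stereocentres are two identical trans C3/C4 pairs. Within a half they are adjacent and can be set together, but the two halves are insulated by the arene and C9 and cannot control each other. One enantiopure monomer, set by reagent control and used twice, is therefore the sensible plan.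

Three features will not survive rough treatment:
- the quinone methide, which is electrophilic at C1;
- the free resorcinols, which oxidise in air under base;
- the benzylic C1–O2 ether, which ionises under protic or Lewis acid because C8a is ortho and para to oxygen.

The C3 and C4 centres are safe as long as the C3–O bond is never broken. The feature that makes the key step possible is the pattern around C4a and C8a: they are neighbours, C8a lies beside O8, and C4a is meta to both oxygens. This is the polarity of a 3-alkoxyaryne, which takes a carbon nucleophile at the distal carbon and an electrophile at the proximal one.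

## Retrosynthesis

**18 ⇒ 17.** The last operation removes hydride from C1 and a phenolic proton from one half of the symmetric tetraphenol 17. Leaving the quinone methide to the end means no other step has to tolerate it. Joining a preformed quinone methide to a resorcinol with formaldehyde would give homo- and hetero-dimers together. The forward step must oxidise once only, and at C1.

**17 ⇒ 15 + 5.** Both C7–C9 bonds are cut. C7 of resorcinol 15 is the only unsubstituted ring carbon and lies between two hydroxyls, so it is the natural nucleophile for formaldehyde 5; the hydroxymethyl compound 16 forms first and is captured by a second molecule of 15. The neighbouring option was to lithiate the dimethyl ether 14 at C7, add a formate ester and reduce with silane and acid. That costs two steps and exposes the acid-labile C1–O2 bond to reducing acid. The precursor is half the size and carries all the stereochemistry.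

**15 ⇒ 14 ⇒ 13.** The phenols are masked as methyl ethers because the earlier organolithium chemistry needs them. The C1–O2 bond of 14 is then cut to give alcohol 13, in which C1 is a silyl-protected benzylic alcohol. Closing the ring at the benzylic carbon leaves the C3–O bond intact, so C3 cannot invert. The forward reactions need an acid mild enough to ionise only the 2,4-dimethoxybenzylic position, and an ether cleavage that leaves the isochroman closed or lets it reclose.

**13 ⇒ 11 ⇒ 10.** The C3–O and C4–H bonds are removed together as water across an (E)-alkene. Syn hydroboration turns the alkene geometry into the trans relationship, and a chiral borane sets the absolute sense, so one step makes both centres (borane 12 is the intermediate). Opening a chiral 2,3-epoxybutane with an aryl-metal would be the neighbouring cut, but it needs a pentasubstituted aryl-metal and a separate C4a–C4 bond formation. Here the alkene comes from the key step. The silyl ether in 11 keeps the hydroxyl of 10 from consuming B–H.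

**10 ⇒ 3 + 4 + 5 (key disconnection).** C4a–C4 and C8a–C1 are cut in one move, which is the vicinal difunctionalisation of aryne 8. The forward sequence is:
- lithiation of fluoroarene 3 at H8a to give 7;
- loss of LiF to give aryne 8;
- addition of the alkenyllithium 6 (from bromide 4) at C4a to give 9;
- capture of 9 at C8a by formaldehyde 5.

Sequential cross-couplings would need two differentiated halogens on a pentasubstituted ring. Here fluorine serves as both directing group and leaving group. The precursors are a tetrasubstituted fluoroarene and two commercial C4 and C1 units.

**3 ⇒ 1.** The C5 methyl is attached by lithiating commercial 1 between fluorine and methoxy (aryllithium 2) and quenching with iodomethane before LiF is lost. This uses the same site-selectivity rule as the key step and replaces a formylation–reduction pair with one step.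

## Roads not taken

**Alternative 1:** The carbocycle of each half would be built from an acyclic hydroxy enone that already carries C3 and C4, and a malonic diester. A base-mediated Michael addition, lactonisation and Claisen condensation would form C4a–C8a, O2–C1 and C7–C8 and give the bicyclic lactone–dione A1. Bridging at the dione stage and late aromatisation would follow.
- Merits: substituents are placed by connectivity, so there is no arene regiochemistry problem. The dione carbon between two carbonyls is a textbook partner for formaldehyde. No aryl ether ever has to be cleaved. On that last point this road is better than the chosen one, which must demethylate an acid-labile isochroman.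
- Weak points: the Michael acceptor is β-branched and α-substituted. The basic cascade can deprotonate the γ-position (C4) of the enone and erase that stereocentre. Two hexasubstituted cyclohexanediones must be dehydrogenated to resorcinols on a bridged tetraketone. C1 arrives at the lactone level in both halves and must be reduced to two different levels, so the halves are still undifferentiated.
- Comparison: the chosen plan is shorter (eight steps), buys the arene instead of making it, and sets C4 only after all strongly basic chemistry is over.

**Alternative 2:** One benzene ring would be made last by a Danheiser benzannulation. Irradiating a dihydropyranyl α-diazo ketone gives a vinylketene (Wolff rearrangement). It combines with a siloxyalkyne that carries the complete other half through C9 ([2+2], 4π opening, 6π closure), forming C7–C8, C5–C6 and C8–C8a and giving A2.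
- Merits: the route is convergent and the two halves emerge differently protected. A2 has one free phenol, one silyl ether and two methoxymethyl ethers, so the final one-site oxidation can be directed. This is a real advantage over the chosen plan, whose last step is at best statistical between two identical halves.
- Weak points: the first half must still be made by some other route. The C3/C4 problem is solved a second time, by different chemistry, in the diazo ketone. The ynol silyl ether of a hindered benzylic alkyne takes several steps. The cycloaddition must assemble a hexasubstituted ring from a disubstituted ketene terminus, where this benzannulation is least efficient.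
- Comparison: the chosen plan uses one monomer twice and one stereochemical solution, and its step count is roughly half.

**Alternative 3:** Both benzene rings would be formed at once from a methylene-linked bis(1-methoxy-1,3-bis(trimethylsilyloxy)diene) and two molecules of a chiral alkynoate. Thermal [4+2] cycloaddition and loss of methanol would form C5–C4a and C8–C8a in each half and give the bis-salicylate A3.
- Merits: two-directional, the bridge is in place from the start, regiochemistry follows from diene polarity, and the phenols arrive free.
- Weak points: the diene is substituted at its central carbon by C9 and at its terminus by methyl. It must bond to an alkyne carbon that bears a secondary alkyl group, and do so twice in one molecule. The propargylic C4–H of the alkynoate is acidic and can racemise through the allenoate. The esters must still be reduced and the rings closed. The final one-site oxidation is as unselective as in the chosen plan.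
- Comparison: this road matches the chosen one in symmetry and beats it in avoiding ether cleavage. The chosen plan answers with a shorter sequence and a key step that has close precedent on the same 3,5-dimethoxyaryne type.

Key step: step 2

Assumptions on the chemistry:
- Formaldehyde 5 is used as the monomer (cracked paraformaldehyde) in step 2 and as formalin in step 7.
- The lithium reagent from (E)-4 keeps its geometry. It is correctly named (Z)-but-2-en-2-yllithium, because lithium ranks below carbon.
- The enantiomer of IpcBH2 is chosen by analogy with the known sense of induction on 1-arylcycloalkenes. The configuration of 13 is to be confirmed (Mosher ester analysis) before proceeding; if the sense is opposite, the reagent from (+)-α-pinene is used.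
- The quinone methide of 18 is drawn as the 6-hydroxy-8-oxo tautomer, which equilibrates with the 8-hydroxy-6-oxo form.

## Route

Step 1
Reactants: 1 1-fluoro-3,5-dimethoxybenzene
Product: 3 1-fluoro-3,5-dimethoxy-2-methylbenzene, via (2-fluoro-4,6-dimethoxyphenyl)lithium 2 (not isolated)
Conditions: n-BuLi (1.05 equiv), THF, −78 °C, 1 h; MeI (1.5 equiv), −78 °C → rt
Reagents that add atoms: iodomethane, CI
Why: Directed ortho-lithiation at the most acidic ring proton, the one flanked by fluorine and methoxy; the ortho-fluoroaryllithium is stable at −78 °C and should be C-methylated before LiF is lost.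

Step 2
Reactants: 3 1-fluoro-3,5-dimethoxy-2-methylbenzene; 4 (E)-2-bromobut-2-ene; 5 formaldehyde
Product: 10 (E)-[2-(but-2-en-2-yl)-4,6-dimethoxy-3-methylphenyl]methanol, via (Z)-but-2-en-2-yllithium 6 (not isolated), via (2-fluoro-4,6-dimethoxy-3-methylphenyl)lithium 7 (not isolated), via 3,5-dimethoxy-6-methylbenzyne 8 (not isolated), via {2-[(2E)-but-2-en-2-yl]-4,6-dimethoxy-3-methylphenyl}lithium 9 (not isolated)
Conditions: 4 (2.5 equiv), t-BuLi (5.0 equiv), THF/Et2O, −78 °C; separately 3, n-BuLi (1.0 equiv), THF, −78 °C, 1 h; solution of 6 added to 7, −78 → 0 °C; CH2O (gas, from cracked paraformaldehyde), −78 °C → rt; H2O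
Reagents that add atoms: none
Why: n-BuLi removes H8a, the ring proton flanked by fluorine and the C8 methoxy group, giving 7, which is stable at −78 °C and loses LiF on warming to form aryne 8. The C8 methoxy group polarises the strained triple bond inductively, so alkenyllithium 6 attacks the distal carbon C4a and the negative charge develops at C8a beside oxygen, where lithium is also chelated; the C5 methyl beside C4a is the only opposing, steric, factor. This addition forms C4a–C4 and gives aryllithium 9, which formaldehyde captures to form C8a–C1. Lithium–bromine exchange on 4 and the reaction of 6 both proceed with retention at the sp2 carbon, so the alkene of 10 is E with the two methyls cis. The closest known reaction type is the three-component coupling of 3-alkoxyarynes, generated from ortho-lithiated fluoroarenes, with organolithium or Grignard nucleophiles and electrophilic capture of the resulting aryl-metal. No ring closes and no stereocentre is formed. The step needs site-selective lithiation (secured by fluorine plus methoxy), regioselective addition (secured by the C8 methoxy group) and geometric integrity of 6 (secured by low temperature in ether solvents); using n-BuLi as base leaves no amine in the flask to protonate 9.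

Step 3
Reactants: 10 (E)-[2-(but-2-en-2-yl)-4,6-dimethoxy-3-methylphenyl]methanol
Product: 11 (E)-{[2-(but-2-en-2-yl)-4,6-dimethoxy-3-methylbenzyl]oxy}(tert-butyl)dimethylsilane
Conditions: TBSCl (1.2 equiv), imidazole (2 equiv), DMF, rt
Reagents that add atoms: tert-butyldimethylsilyl chloride, CC(C)(C)[Si](C)(C)Cl
Why: Standard silylation of a primary alcohol; the ether keeps the hydroxyl from consuming B–H and from tethering the borane in step 4, and is later the leaving group for ring closure.

Step 4
Reactants: 11 (E)-{[2-(but-2-en-2-yl)-4,6-dimethoxy-3-methylbenzyl]oxy}(tert-butyl)dimethylsilane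
Product: 13 (2R,3S)-3-[2-({[tert-butyl(dimethyl)silyl]oxy}methyl)-3,5-dimethoxy-6-methylphenyl]butan-2-ol, via isopinocampheyl(sec-alkyl)borane 12 (not isolated)
Conditions: IpcBH2 from (−)-α-pinene (1.3 equiv), THF, −25 °C; then 3 M NaOH, 30% H2O2, 0 °C → rt
Reagents that add atoms: hydrogen peroxide, OO
Why: Brown asymmetric hydroboration of a trisubstituted alkene: boron adds to the less substituted carbon (future C3) and hydrogen to the aryl-bearing carbon (future C4) in a syn fashion, so the E alkene gives only the (2R,3S)/(2S,3R) pair, which corresponds to the trans ring relationship. The chiral isopinocampheyl group selects the alkene face and thereby sets both centres, and oxidation of 12 replaces boron by hydroxyl with retention.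

Step 5
Reactants: 13 (2R,3S)-3-[2-({[tert-butyl(dimethyl)silyl]oxy}methyl)-3,5-dimethoxy-6-methylphenyl]butan-2-ol
Product: 14 (3R,4S)-6,8-dimethoxy-3,4,5-trimethyl-3,4-dihydro-1H-isochromene
Conditions: p-TsOH·H2O (10 mol %), CH2Cl2 (0.02 M), 0 °C → rt
Reagents that add atoms: none
Why: Acid ionises the 2,4-dimethoxybenzylic C–O bond of the silyl ether to a stabilised benzylic cation, which the C3 hydroxyl captures in a six-membered cycloetherification. The C3–O bond is never broken and C4a is meta to both methoxy groups, so no phenonium pathway threatens C3 or C4; dilution suppresses intermolecular attack by C7.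

Step 6
Reactants: 14 (3R,4S)-6,8-dimethoxy-3,4,5-trimethyl-3,4-dihydro-1H-isochromene
Product: 15 (3R,4S)-3,4,5-trimethyl-3,4-dihydro-1H-isochromene-6,8-diol
Conditions: BBr3 (5 equiv), CH2Cl2, −78 → 0 °C; H2O, 0 °C → rt
Reagents that add atoms: none
Why: Lewis-acid O-demethylation of aryl methyl ethers with BBr3. Any transient opening of the benzylic C1–O2 bond should be reversed on aqueous work-up, because a 2,4-dihydroxybenzyl position recloses onto the C3 oxygen through its quinone methide; holding the temperature at or below 0 °C protects the secondary C3–O bond.

Step 7
Reactants: 15 (3R,4S)-3,4,5-trimethyl-3,4-dihydro-1H-isochromene-6,8-diol (2 equiv); 5 formaldehyde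
Product: 17 7,7'-methylenebis[(3R,4S)-3,4,5-trimethyl-3,4-dihydro-1H-isochromene-6,8-diol], via (3R,4S)-7-(hydroxymethyl)-3,4,5-trimethyl-3,4-dihydro-1H-isochromene-6,8-diol 16 (not isolated)
Conditions: 37% aq. CH2O (0.5 equiv), K2CO3 (0.2 equiv), degassed MeOH/H2O, argon, rt → 40 °C
Reagents that add atoms: none
Why: Lederer–Manasse hydroxymethylation of the resorcinol at C7, its only free ring position, gives 16, which loses water to an ortho-quinone methide that a second molecule of 15 captures at C7. This is the classical formaldehyde bridging of resorcinols and phloroglucinols; no further ring position is free, so the reaction stops at the dimer.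

Step 8
Reactants: 17 7,7'-methylenebis[(3R,4S)-3,4,5-trimethyl-3,4-dihydro-1H-isochromene-6,8-diol]
Product: 18 (3R,4S)-7-{[(3R,4S)-6,8-dihydroxy-3,4,5-trimethyl-3,4-dihydro-1H-isochromen-7-yl]methyl}-6-hydroxy-3,4,5-trimethyl-3,4-dihydro-8H-isochromen-8-one
Conditions: DDQ (1.0 equiv, slow addition), 1,4-dioxane, argon, 10 °C → rt
Reagents that add atoms: none
Why: DDQ dehydrogenation of a phenolic isochroman: hydride leaves C1, which is benzylic, α to the ring oxygen and ortho/para to the two hydroxyls, and loss of a phenolic proton gives the vinylogous-ester quinone methide, as in the oxidation of dihydrocitrinin-type isochromans. One equivalent of oxidant limits the reaction to one half, unreacted 17 is to be recovered and recycled, and C3 and C4 are untouched.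

## Compound list

1 | 1-fluoro-3,5-dimethoxybenzene | COc1cc(F)cc(OC)c1 | starting material
2 | (2-fluoro-4,6-dimethoxyphenyl)lithium | [Li]c1c(F)cc(OC)cc1OC | intermediate
3 | 1-fluoro-3,5-dimethoxy-2-methylbenzene | COc1cc(OC)c(C)c(F)c1 | intermediate
4 | (E)-2-bromobut-2-ene | C/C=C(\C)Br | starting material
5 | formaldehyde | C=O | starting material
6 | (Z)-but-2-en-2-yllithium | C/C=C(\C)[Li] | intermediate
7 | (2-fluoro-4,6-dimethoxy-3-methylphenyl)lithium | [Li]c1c(F)c(C)c(OC)cc1OC | intermediate
8 | 3,5-dimethoxy-6-methylbenzyne (1,2-didehydro-3,5-dimethoxy-6-methylbenzene) | COC1=CC(OC)=C(C)C#C1 | intermediate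
9 | {2-[(2E)-but-2-en-2-yl]-4,6-dimethoxy-3-methylphenyl}lithium | C/C=C(\C)c1c(C)c(OC)cc(OC)c1[Li] | intermediate
10 | (E)-[2-(but-2-en-2-yl)-4,6-dimethoxy-3-methylphenyl]methanol | C/C=C(\C)c1c(C)c(OC)cc(OC)c1CO | intermediate
11 | (E)-{[2-(but-2-en-2-yl)-4,6-dimethoxy-3-methylbenzyl]oxy}(tert-butyl)dimethylsilane | C/C=C(\C)c1c(C)c(OC)cc(OC)c1CO[Si](C)(C)C(C)(C)C | intermediate
12 | (isopinocampheyl){3-[2-({[tert-butyl(dimethyl)silyl]oxy}methyl)-3,5-dimethoxy-6-methylphenyl]butan-2-yl}borane, isopinocampheyl group from (−)-α-pinene, boron in the position and orientation of the later (2R)-hydroxyl | C[C@@H]1[C@@H](B[C@H](C)[C@@H](C)c3c(C)c(OC)cc(OC)c3CO[Si](C)(C)C(C)(C)C)C[C@H]2C[C@@H]1C2(C)C | intermediate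
13 | (2R,3S)-3-[2-({[tert-butyl(dimethyl)silyl]oxy}methyl)-3,5-dimethoxy-6-methylphenyl]butan-2-ol | C[C@@H](O)[C@@H](C)c1c(C)c(OC)cc(OC)c1CO[Si](C)(C)C(C)(C)C | intermediate
14 | (3R,4S)-6,8-dimethoxy-3,4,5-trimethyl-3,4-dihydro-1H-isochromene | COc1cc(OC)c(C)c2c1CO[C@H](C)[C@H]2C | intermediate
15 | (3R,4S)-3,4,5-trimethyl-3,4-dihydro-1H-isochromene-6,8-diol | Oc1cc(O)c(C)c2c1CO[C@H](C)[C@H]2C | intermediate
16 | (3R,4S)-7-(hydroxymethyl)-3,4,5-trimethyl-3,4-dihydro-1H-isochromene-6,8-diol | OCc1c(O)c(C)c2c(c1O)CO[C@H](C)[C@H]2C | intermediate
17 | 7,7'-methylenebis[(3R,4S)-3,4,5-trimethyl-3,4-dihydro-1H-isochromene-6,8-diol] | C(c1c(O)c(C)c2c(c1O)CO[C@H](C)[C@H]2C)c1c(O)c(C)c2c(c1O)CO[C@H](C)[C@H]2C | intermediate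
18 | (3R,4S)-7-{[(3R,4S)-6,8-dihydroxy-3,4,5-trimethyl-3,4-dihydro-1H-isochromen-7-yl]methyl}-6-hydroxy-3,4,5-trimethyl-3,4-dihydro-8H-isochromen-8-one | CC1=C2C(=CO[C@H](C)[C@H]2C)C(=O)C(Cc2c(O)c(C)c3c(c2O)CO[C@H](C)[C@H]3C)=C1O | target

## Step count and risk

Total: 8 steps. Longest linear sequence: 8 steps (1 → 18); compounds 4 and 5 are commercial.

**Step 2 (key step).** The most likely failure is loss of material in the capture sequence. Aryllithium 9 or residual n-BuLi can compete with 6 for aryne 8, giving oligomeric biaryls or a butylated arene. The hindered 9 may also be only partly hydroxymethylated by formaldehyde, which polymerises readily, so that proton quench takes over. A smaller risk is erosion of regioselectivity by the C5 methyl beside C4a. Transmetalating 6 to the magnesium reagent with MgBr2 is a conditions-level remedy. The fallback changes the C1 unit. It sets out from 3 with 4 as before, but captures the aryl-metal with carbon dioxide, a reliable electrophile for hindered aryllithiums, to give 2-[(2E)-but-2-en-2-yl]-4,6-dimethoxy-3-methylbenzoic acid F1. F1 is freed from neutral by-products by base extraction and reduced with LiAlH4 in THF, returning to the route at 10.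

**Step 4.** The likely failure is poor facial selectivity or slow reaction. The aryl group is twisted out of the alkene plane and flanked by methyl and silyloxymethyl groups, a situation not covered by the simple aryl-alkene precedents. The fallback separates diastereo- from enantiocontrol. From 11, hydroboration with BH3·SMe2 and NaOH/H2O2 should give the racemic alcohol rac-(2R*,3S*)-3-[2-({[tert-butyl(dimethyl)silyl]oxy}methyl)-3,5-dimethoxy-6-methylphenyl]butan-2-ol F2 as a single diastereomer, since syn addition is intrinsic. Kinetic resolution with Candida antarctica lipase B and vinyl acetate should, by the Kazlauskas rule, acylate the (2R)-carbinol and give (2R,3S)-3-[2-({[tert-butyl(dimethyl)silyl]oxy}methyl)-3,5-dimethoxy-6-methylphenyl]butan-2-yl acetate F3. The slower (2S,3R)-3-[2-({[tert-butyl(dimethyl)silyl]oxy}methyl)-3,5-dimethoxy-6-methylphenyl]butan-2-ol F4 is left behind and separated. Methanolysis of F3 (K2CO3, MeOH) returns to the route at 13.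

**Step 6.** The likely failure is irreversible diversion after BBr3 ionises the benzylic C1–O2 bond. The benzylic bromide could alkylate C7 of another molecule, or the boron-bound C3 oxygen could be replaced by bromide, with loss of material or of the C3 configuration. The fallback raises C1 to the lactone level before demethylation, where BBr3 cleavage is well behaved. From 14:
- benzylic oxidation (KMnO4 on CuSO4·5H2O, CH2Cl2) gives (3R,4S)-6,8-dimethoxy-3,4,5-trimethylisochroman-1-one F5;
- BBr3 gives (3R,4S)-6,8-dihydroxy-3,4,5-trimethylisochroman-1-one F6;
- partial reduction with i-Bu2AlH brings C1 to the aldehyde level, which in this series exists as the quinone methide (3R,4S)-6-hydroxy-3,4,5-trimethyl-3,4-dihydro-8H-isochromen-8-one F7;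
- NaBH4 in MeOH reduces F7 at C1 and returns to the route at 15.

**Step 8.** The likely failure is lack of selectivity. The two halves of 17 are identical and electronically insulated, so mono-oxidation is at best statistical and over-oxidation to the bis-quinone methide competes. Hydride abstraction from the doubly benzylic C9 is a second possible pathway. The fallback joins two different monomers so that only one half ever meets the oxidant. From 15, a Mannich reaction with 5 and dimethylamine gives (3R,4S)-7-[(dimethylamino)methyl]-3,4,5-trimethyl-3,4-dihydro-1H-isochromene-6,8-diol F8. Separately, 15 is oxidised with one equivalent of DDQ to the monomeric quinone methide (3R,4S)-6-hydroxy-3,4,5-trimethyl-3,4-dihydro-8H-isochromen-8-one F7, which has no C9 and only one oxidisable ring. Heating F8 with F7 in toluene releases dimethylamine and generates the ortho-quinone methide of the resorcinol half. The nucleophilic C7 of F7 adds to it in a conjugate fashion, returning to the route at 18.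

## Further compounds

F1 | step 2 | 2-[(2E)-but-2-en-2-yl]-4,6-dimethoxy-3-methylbenzoic acid | C/C=C(\C)c1c(C)c(OC)cc(OC)c1C(=O)O
F2 | step 4 | rac-(2R*,3S*)-3-[2-({[tert-butyl(dimethyl)silyl]oxy}methyl)-3,5-dimethoxy-6-methylphenyl]butan-2-ol (both enantiomers) | C[C@@H](O)[C@@H](C)c1c(C)c(OC)cc(OC)c1CO[Si](C)(C)C(C)(C)C.C[C@H](O)[C@H](C)c1c(C)c(OC)cc(OC)c1CO[Si](C)(C)C(C)(C)C
F3 | step 4 | (2R,3S)-3-[2-({[tert-butyl(dimethyl)silyl]oxy}methyl)-3,5-dimethoxy-6-methylphenyl]butan-2-yl acetate | C[C@@H](OC(C)=O)[C@@H](C)c1c(C)c(OC)cc(OC)c1CO[Si](C)(C)C(C)(C)C
F4 | step 4 | (2S,3R)-3-[2-({[tert-butyl(dimethyl)silyl]oxy}methyl)-3,5-dimethoxy-6-methylphenyl]butan-2-ol | C[C@H](O)[C@H](C)c1c(C)c(OC)cc(OC)c1CO[Si](C)(C)C(C)(C)C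
F5 | step 6 | (3R,4S)-6,8-dimethoxy-3,4,5-trimethylisochroman-1-one | COc1cc(OC)c(C)c2c1C(=O)O[C@H](C)[C@H]2C
F6 | step 6 | (3R,4S)-6,8-dihydroxy-3,4,5-trimethylisochroman-1-one | Oc1cc(O)c(C)c2c1C(=O)O[C@H](C)[C@H]2C
F7 | step 6 | (3R,4S)-6-hydroxy-3,4,5-trimethyl-3,4-dihydro-8H-isochromen-8-one | CC1=C2C(=CO[C@H](C)[C@H]2C)C(=O)C=C1O
F8 | step 8 | (3R,4S)-7-[(dimethylamino)methyl]-3,4,5-trimethyl-3,4-dihydro-1H-isochromene-6,8-diol | CN(C)Cc1c(O)c(C)c2c(c1O)CO[C@H](C)[C@H]2C
A1 | alternative 1 | (3R,4S)-3,4,5-trimethylhexahydro-1H-isochromene-1,6,8-trione (ring-fusion and C5 centres as a mixture) | CC1C(=O)CC(=O)C2C1[C@H](C)[C@@H](C)OC2=O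
A2 | alternative 2 | (3R,4S)-7-{[(3R,4S)-6,8-bis(methoxymethoxy)-3,4,5-trimethylisochroman-7-yl]methyl}-3,4,5-trimethyl-6-(triisopropylsilyloxy)isochroman-8-ol | CC(C)[Si](C(C)C)(C(C)C)Oc1c(C)c2c(c(O)c1Cc1c(OCOC)c(C)c3c(c1OCOC)CO[C@H](C)[C@H]3C)CO[C@H](C)[C@H]2C
A3 | alternative 3 | dimethyl 3,3'-methylenebis{6-[(2S,3R)-3-(tert-butyldimethylsilyloxy)butan-2-yl]-2,4-dihydroxy-5-methylbenzoate} | COC(=O)c1c(O)c(Cc2c(O)c(C)c([C@H](C)[C@@H](C)O[Si](C)(C)C(C)(C)C)c(C(=O)OC)c2O)c(O)c(C)c1[C@H](C)[C@@H](C)O[Si](C)(C)C(C)(C)C
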